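The numbers in the tables were generated by integration with constants of no real substance.

0.214 is the number I carry to this flask: the peak share, meaning the peak reading of target per equivalent of reagent charged, averaged over the cedar, alder and larch runs. It says how much target stands at the peak for each unit of reagent put in.

| flask | substrate | reagent | remark | time |
|---|---|---|---|---|
| cedar | 0.40 M | 0.30 equiv | run made earlier |  |
| alder | 0.40 M | 0.45 equiv | run made earlier |  |
| larch | 0.60 M | 0.60 equiv | run made earlier |  |
| flask | 0.40 M | 0.600 equiv |  | 20 h |

| run | time / h | target / % | substrate / % |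
|---|---|---|---|
| cedar | 0.667 | 2.5 | 84.0 |
| cedar | 1.33 | 4.7 | 75.9 |
| cedar | 2.50 | 6.5 | 70.6 |
| cedar | 5.00 | 5.6 | 66.0 |
| cedar | 10.0 | 4.3 | 65.3 |
| cedar | 20.0 | 3.6 | 64.3 |
| alder | 0.667 | 3.7 | 77.0 |
| alder | 1.33 | 7.6 | 65.4 |
| alder | 2.50 | 10.2 | 56.8 |
| alder | 5.00 | 8.3 | 51.8 |
| alder | 10.0 | 5.5 | 48.4 |
| alder | 20.0 | 5.9 | 48.2 |
| larch | 0.667 | 6.4 | 62.0 |
| larch | 1.50 | 11.8 | 47.9 |
| larch | 4.00 | 12.0 | 35.0 |
| larch | 8.00 | 8.5 | 31.3 |
| larch | 20.0 | 7.2 | 30.1 |

(readings scatter by 0.5 percentage points)

- the moment within 20 h at which there is most target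
- the amount of target, in percent of the substrate charged, at that time



The cedar, alder and larch runs give shares of 0.217, 0.227 and 0.200. They spread over 0.0267, and a scatter of 0.5 percentage points moves the cedar share by 0.0167, so I accept one number for the height, although larch has another substrate concentration. But one number holds no clock. The cedar run reads more target at 2.50 h than at the readings on either side, and the alder run does the same; both share the flask's 0.40 M of substrate. For the flask I therefore commit to 12.9% near 2.50 h.

The forecast says 13.2% at 3.2 h, holding that “the peak time is only weakly concentration dependent”.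

The flask gives 12.8% at 2.87 h.

    substrate + reagent → intermediate + released group (k = 0.0483 M⁻¹ min⁻¹)
    intermediate ⇌ target (K = 3.60, k = 0.00954 min⁻¹)
    intermediate ⇌ isomer of the product A (K = 2.10, k = 7.81 × 10⁻⁴ min⁻¹)
    target ⇌ isomer of the product B (K = 5.10, k = 0.0127 min⁻¹)
    substrate + intermediate → side product (k = 0.00558 M⁻¹ min⁻¹)

The flask's own share is 0.213, beside the 0.214 I carried. On a neighbour flask, the same as the flask but charged with 0.150 equiv of reagent, the share gives a peak of 3.21%, and that neighbour flask gives 3.42%. The reagent is the limiting reagent there, with 0% of its charge left at 20.0 h, when that neighbour flask still holds 81.7% substrate.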